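The numbers were set for the occasion, and the outcome is calculated.

The main step used nucleophile more slowly than self-condensation just after the start of this flask, at 0.44 of its rate, so I asked how much target the nucleophile could buy.

electrophile 0.050 M; nucleophile 0.0500 M; buffer base 0.0100 M; buffer acid 5.00 mM; scavenger 0.0250 M; time 12 s

    scavenger + leaving group → scavenged by-product (k1 = 6.44 M⁻¹ s⁻¹)
    protonated nucleophile ⇌ nucleophile + acid, settled at all times (K2 = 1.3 × 10⁻⁹ M)
    2 nucleophile → self-condensation product (k3 = 4.60 M⁻¹ s⁻¹)
    buffer acid ⇌ buffer base + acid, settled at all times (K4 = 3.2 × 10⁻⁷ M)
    electrophile + nucleophile → acid + target + leaving group (k5 = 3.65 M⁻¹ s⁻¹)
    electrophile + leaving group ⇌ idle adduct, settled at all times (K6 = 7.41 M⁻¹)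

- acid is the free proton; pH is minus the decimal logarithm of its molar concentration
- amounts and yields of leaving group count idle adduct too
- for a step with 2 of a species take k times the square, and two of it per event
- what has gone from electrophile into another species counts as reacted, even if it can come back
- run time (flask): 12 s

1. part of the electrophile that has reacted at 12 s
2. pH of the solution at 12 s

**Main step.** I wrote all amounts as fractions of the charged electrophile. Buffer acid gave its proton to nucleophile on mixing because its constant far exceeds that of protonated nucleophile, so free nucleophile began at b = 0.900. For the same reason, the acid from each turn took a second nucleophile, so each target cost two. The main step alone would have spent that reserve at b divided by two, 45.0% of target. Buffer base can take acid as well, which raises the reserve to 1.20 and the main step's stop to 60.0%.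

**Adding self-condensation.** This step also costs two free nucleophile per turn, but its rate goes with the square of n, the free fraction. I held electrophile at its charge and put s = 0.793, a selectivity factor. Dividing the target rate by the fall of n removed time: each unit of n lost gave s over two times (s + n) of target. Integrating from b to nothing gave s divided by two, times the natural logarithm of one plus b over s, which was 30.1%, the target that reserve b buys. Starting from the larger reserve, with buffer base counted, the same integral gave 36.5%. With electrophile held at its charge, the main step alone halves n in 1.90 s, and the run lasted 6.32 of these.

**The rest.** Free leaving group has a half-life of 4.3 s against scavenger, shorter than the run. Counting its decay from one nucleophile half-life and binding it at 0.37 per free unit, I got idle adduct of 2.19%, so 32.3% reacted. I reckoned no pH: the integral runs n down to nothing, so it gives no ratio of forms at the asked time.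

**The result.** The forecast gave 30.7% and pH 7.7, on the ground that “Each target formed releases a proton, which protonates another nucleophile”. The simulation gave 30.9% reacted and pH 7.67.

**Not at rest.** At 12.0 s this flask held target at 28.5%, under the 30.1% that reserve b buys, with 2.2% of its nucleophile free. For the neighbour charged with 0.12 M of electrophile, the same integral gave 15.4%, and that flask held 16.3%. Left ten times as long, this flask still moved: target reached 34.6%, more than 30.1% but less than the 36.5% of the larger reserve, and the reacted part reached 34.7%. Buffer acid went from 18.9% to 121% of its own charge, and scavenger fell from 65.8% to 32.2%.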